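**Plan**

1. Core numbering: C1 (methyl-bearing fusion carbon), C2, C3, C4 (ester carbinol with isopropyl), C5 (fusion CH), C6 (CHOH), C7=C8(CH3), C9 (C=O), C10 (CH2); five-membered ring C1–C5, seven-membered ring C1/C5–C10.
2. Enabling feature: the seven-membered ring is a five-carbon unit C1–C10–C9(=O)–C8–C7 closed by the two-carbon unit C5–C6, and C5 is held to C1 by the chain C4–C3–C2. This is the product pattern of an alkyne tethered to a 1-siloxy-1-alkenylcyclopropane.
3. Cuts: the C4–O aroyl bond, the C8–CH3 bond and the C7=C8 unsaturation, the C6–O and C5–H bonds (hydroboration), then C1–C5 and C6–C7 in one operation. The acyclic precursor is cut at C5≡C6 (aldehyde homologation), C1–C2 (B-alkyl Suzuki coupling) and C2–C3 (epoxide homologation).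
4. Forward: an (E)-alkenyl iodide carrying C1, C10, C9 and the cyclopropane is joined to a C4 building block and the alkyne is installed. The rhodium-catalysed cycloaddition then closes the five- and the seven-membered ring together. The bicycle is ketalised at C9, acylated at C4, hydroborated at C5=C6, methylated at C8 and dehydrogenated.
5. Stereochemistry: C4 comes from a Sharpless asymmetric epoxidation, C1 is set in the cycloaddition under control of C4, and C5 and C6 are set together in the hydroboration on the face opposite the C1 methyl group. C8 ends trigonal.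

Key step: step 16

Remark on the chemistry (assumption): the cyclopropane carries no methyl group, so its two ring bonds are equivalent and the face at C1 is decided by C4 alone. The C8 methyl group is added in step 23, and the C8 epimers formed there converge in step 24.

Locants in the names of the bicyclic compounds 23–36 follow the core numbering of the plan.

**Alkenyl iodide (steps 1–3)**

Step 1
Reactants: 1 (1-ethoxycyclopropoxy)trimethylsilane; 2 prop-1-yn-1-ylmagnesium bromide
Product: 4 1-(prop-1-yn-1-yl)cyclopropan-1-ol, via 1-ethoxycyclopropan-1-ol 3 (not isolated)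
Conditions: MeOH, rt, then evaporate; 2 (2.2 equiv), THF, 0 °C to reflux; aq. NH4Cl
Reagents that add atoms: none
Why: Methanolysis of the silyl ketal gives the cyclopropanone hemiketal, which the Grignard reagent deprotonates to release cyclopropanone in situ for 1,2-addition of a second equivalent (Grignard addition to a cyclopropanone equivalent).

Step 2
Reactants: 4 1-(prop-1-yn-1-yl)cyclopropan-1-ol
Product: 5 tert-butyldimethyl{[1-(prop-1-yn-1-yl)cyclopropyl]oxy}silane
Conditions: t-BuMe2SiCl, imidazole, DMF, rt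
Reagents that add atoms: tert-butyldimethylsilyl chloride, CC(C)(C)[Si](C)(C)Cl
Why: Silyl ether formation with a silyl chloride and imidazole, chosen because it is free of acid that could ring-expand the alkynylcyclopropanol.

Step 3
Reactants: 5 tert-butyldimethyl{[1-(prop-1-yn-1-yl)cyclopropyl]oxy}silane
Product: 7 tert-butyl({1-[(E)-2-iodoprop-1-en-1-yl]cyclopropyl}oxy)dimethylsilane, via the (E)-alkenylzirconocene chloride 6 (not isolated)
Conditions: Cp2Zr(H)Cl, THF, rt to 40 °C; then I2, 0 °C
Reagents that add atoms: iodine, II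
Why: Hydrozirconation adds Zr–H syn with zirconium on the less hindered, methyl-bearing alkyne carbon, and iodinolysis proceeds with retention, which gives the (E)-2-iodoalkene with iodine trans to the cyclopropane.

**Aroyl chloride (steps 4–5)**

Step 4
Reactants: 8 4-hydroxybenzoic acid
Product: 9 tert-butyldimethylsilyl 4-[(tert-butyldimethylsilyl)oxy]benzoate
Conditions: t-BuMe2SiCl (2.3 equiv), imidazole, DMF, rt
Reagents that add atoms: tert-butyldimethylsilyl chloride, CC(C)(C)[Si](C)(C)Cl
Why: Silylation of both the phenol and the carboxylic acid (silyl ether and silyl ester formation) under standard imidazole conditions.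

Step 5
Reactants: 9 tert-butyldimethylsilyl 4-[(tert-butyldimethylsilyl)oxy]benzoate
Product: 10 4-[(tert-butyldimethylsilyl)oxy]benzoyl chloride
Conditions: (COCl)2, DMF (cat.), CH2Cl2, 0 °C to rt
Reagents that add atoms: oxalyl chloride, O=C(Cl)C(Cl)=O
Why: The silyl ester is converted directly into the acid chloride by the Vilsmeier chloride formed from oxalyl chloride and DMF, under neutral conditions that leave the aryl silyl ether intact.

**Precursor (steps 6–15)**

Step 6
Reactants: 11 3-methylbutanal
Product: 12 3-methyl-2-methylidenebutanal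
Conditions: aq. CH2O, pyrrolidine (10 mol%), EtCO2H (10 mol%), i-PrOH, 45 °C
Reagents that add atoms: formaldehyde, C=O
Why: Amine-catalysed Mannich condensation with formaldehyde followed by elimination (α-methylenation of an aldehyde).

Step 7
Reactants: 12 3-methyl-2-methylidenebutanal
Product: 13 3-methyl-2-methylidenebutan-1-ol
Conditions: NaBH4, CeCl3·7H2O, MeOH, 0 °C
Reagents that add atoms: none
Why: Luche reduction gives clean 1,2-reduction of the enal to the allylic alcohol.

Step 8
Reactants: 13 3-methyl-2-methylidenebutan-1-ol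
Product: 14 [(2R)-2-(propan-2-yl)oxiran-2-yl]methanol
Conditions: Ti(OiPr)4 (10 mol%), D-(−)-diethyl tartrate (12 mol%), t-BuOOH, 4 Å MS, CH2Cl2, −20 °C
Reagents that add atoms: tert-butyl hydroperoxide, CC(C)(C)OO
Why: Sharpless asymmetric epoxidation of a 2-substituted allylic alcohol, in which the titanium tartrate complex delivers oxygen to one alkene face and so sets C4; D-(−)-tartrate is the antipode that leads to the (R)-epoxy alcohol.

Step 9
Reactants: 14 [(2R)-2-(propan-2-yl)oxiran-2-yl]methanol
Product: 15 (2S)-2-{[(4-methoxyphenyl)methoxy]methyl}-2-(propan-2-yl)oxirane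
Conditions: NaH, 4-MeOC6H4CH2Cl, Bu4NI (cat.), THF/DMF, 0 °C to rt
Reagents that add atoms: 4-methoxybenzyl chloride, COc1ccc(CCl)cc1
Why: Williamson ether synthesis on the primary alkoxide, which protects the future C5 oxygen orthogonally to the silyl ethers (the descriptor changes by priority only).

Step 10
Reactants: 15 (2S)-2-{[(4-methoxyphenyl)methoxy]methyl}-2-(propan-2-yl)oxirane
Product: 16 (3S)-3-{[(4-methoxyphenyl)methoxy]methyl}-4-methylpent-1-en-3-ol
Conditions: Me3SI, n-BuLi, THF, −10 °C to rt
Reagents that add atoms: trimethylsulfonium iodide, C[S+](C)C.[I-]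
Why: Dimethylsulfonium methylide opens the epoxide at its CH2 terminus and a second equivalent eliminates dimethyl sulfide from the betaine, the known one-carbon homologation of epoxides to allylic alcohols, which leaves the C4 stereocentre untouched.

Step 11
Reactants: 16 (3S)-3-{[(4-methoxyphenyl)methoxy]methyl}-4-methylpent-1-en-3-ol
Product: 17 triethyl{[(3S)-3-{[(4-methoxyphenyl)methoxy]methyl}-4-methylpent-1-en-3-yl]oxy}silane
Conditions: Et3SiOTf, 2,6-lutidine, CH2Cl2, 0 °C
Reagents that add atoms: triethylsilyl trifluoromethanesulfonate, CC[Si](CC)(CC)OS(=O)(=O)C(F)(F)F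
Why: Silylation of a hindered tertiary alcohol with a silyl triflate and 2,6-lutidine.

Step 12
Reactants: 17 triethyl{[(3S)-3-{[(4-methoxyphenyl)methoxy]methyl}-4-methylpent-1-en-3-yl]oxy}silane; 7 tert-butyl({1-[(E)-2-iodoprop-1-en-1-yl]cyclopropyl}oxy)dimethylsilane
Product: 19 1-methoxy-4-({[(2R,5E)-6-{1-[(tert-butyldimethylsilyl)oxy]cyclopropyl}-5-methyl-2-(propan-2-yl)-2-[(triethylsilyl)oxy]hex-5-en-1-yl]oxy}methyl)benzene, via the B-alkyl-9-borabicyclo[3.3.1]nonane 18 (not isolated)
Conditions: 9-BBN, THF, rt to 50 °C; then 7, Pd(dppf)Cl2 (5 mol%), AsPh3, Cs2CO3, DMF/H2O, rt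
Reagents that add atoms: none
Why: 9-BBN hydroborates the monosubstituted alkene at its terminus and the alkylborane is joined to the alkenyl iodide by B-alkyl Suzuki–Miyaura coupling with retention of the (E) geometry.

Step 13
Reactants: 19 the 4-methoxybenzyl ether from step 12
Product: 20 (2R,5E)-6-{1-[(tert-butyldimethylsilyl)oxy]cyclopropyl}-5-methyl-2-(propan-2-yl)-2-[(triethylsilyl)oxy]hex-5-en-1-ol
Conditions: DDQ, CH2Cl2/pH 7 buffer, 0 °C
Reagents that add atoms: none
Why: Oxidative cleavage of the 4-methoxybenzyl ether by DDQ under buffered conditions that spare the silyl ethers and the acid-sensitive siloxycyclopropane.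

Step 14
Reactants: 20 (2R,5E)-6-{1-[(tert-butyldimethylsilyl)oxy]cyclopropyl}-5-methyl-2-(propan-2-yl)-2-[(triethylsilyl)oxy]hex-5-en-1-ol
Product: 21 (2R,5E)-6-{1-[(tert-butyldimethylsilyl)oxy]cyclopropyl}-5-methyl-2-(propan-2-yl)-2-[(triethylsilyl)oxy]hex-5-enal
Conditions: Dess–Martin periodinane, NaHCO3, CH2Cl2, 0 °C to rt
Reagents that add atoms: none
Why: Dess–Martin oxidation of the neopentyl-type primary alcohol under buffered conditions; the aldehyde has no α-hydrogen and cannot epimerise.

Step 15
Reactants: 21 (2R,5E)-6-{1-[(tert-butyldimethylsilyl)oxy]cyclopropyl}-5-methyl-2-(propan-2-yl)-2-[(triethylsilyl)oxy]hex-5-enal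
Product: 22 tert-butyl({1-[(1E,5R)-2-methyl-5-(propan-2-yl)-5-[(triethylsilyl)oxy]hept-1-en-6-yn-1-yl]cyclopropyl}oxy)dimethylsilane
Conditions: MeC(O)C(N2)P(O)(OMe)2, K2CO3, MeOH, 0 °C to rt
Reagents that add atoms: dimethyl (1-diazo-2-oxopropyl)phosphonate, COP(=O)(OC)C(=[N+]=[N-])C(C)=O
Why: Seyferth–Gilbert homologation in its Ohira–Bestmann form converts the non-enolisable aldehyde into the terminal alkyne (C5≡C6) under mild base that the silyl ethers tolerate.

**Key step and completion (steps 16–25)**

Step 16
Reactants: 22 tert-butyl({1-[(1E,5R)-2-methyl-5-(propan-2-yl)-5-[(triethylsilyl)oxy]hept-1-en-6-yn-1-yl]cyclopropyl}oxy)dimethylsilane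
Product: 23 cycloadduct (1R,4R)-9-(tert-butyldimethylsilyloxy)-1-methyl-4-(propan-2-yl)-4-(triethylsilyloxy)hydroazulene-5,9-diene (C5=C6 alkene, C9=C10 silyl enol ether; azulene name (3R,8aR)-7-[(tert-butyldimethylsilyl)oxy]-8a-methyl-3-(propan-2-yl)-3-[(triethylsilyl)oxy]-1,2,3,5,6,8a-hexahydroazulene)
Conditions: [Rh(CO)2Cl]2 (5 mol%), toluene, 80 °C
Reagents that add atoms: none
Why: Monovalent rhodium binds the alkyne and the alkenylcyclopropane of 22, opens one of the two equivalent C9–CH2 cyclopropane bonds to a trivalent rhodacyclohexene (σ-alkyl at C7, π-allyl over C9–C10–C1), inserts the tethered alkyne at the allyl terminus to form C1–C5, and forms C6–C7 by reductive elimination. The closest known reaction type is the rhodium-catalysed intramolecular [5+2] cycloaddition of alkyne-tethered vinylcyclopropanes, which tolerates 1-oxygenated cyclopropanes and alkene termini that become quaternary. The cyclopentene closes by 5-exo migratory insertion of the alkyne into the Rh–C1 bond over the three-atom tether C2–C3–C4, and the cycloheptadiene closes by C(sp2)–C(sp3) reductive elimination from the eight-membered rhodacycle. The one new stereocentre, C1, is controlled by C4: the isopropyl group, which has the larger near-range demand of the two propargylic substituents, should take the face of the forming cyclopentene that carries the flat allyl carbon C10 and avoid the C1 methyl group, which leaves the silyloxy group cis to that methyl group as in the target. This facial selectivity is the only selectivity the step needs and is not secured by precedent: with an unsubstituted cyclopropane the choice between the two ring bonds is the same as the choice of face, the tether fixes the regiochemistry, and the siloxy group both activates the ring and delivers C9 as a silyl enol ether.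

Step 17
Reactants: 23 cycloadduct
Product: 24 (1R,4R)-C9 ethylene ketal of the C5=C6 alkene bearing the C4 triethylsilyl ether
Conditions: HOCH2CH2OH, PPTS, benzene, reflux (Dean–Stark)
Reagents that add atoms: ethane-1,2-diol, OCCO
Why: Acid-catalysed ketalisation, in which protonation of the silyl enol ether at C10 gives the C9 oxocarbenium ion that the diol captures with loss of silanol, while the mild acid leaves the tertiary allylic silyl ether in place.

Step 18
Reactants: 24 ketal silyl ether
Product: 25 (1R,4R)-C9 ethylene ketal of the C5=C6 alkene bearing the free C4 tertiary alcohol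
Conditions: Bu4NF, THF, rt to 45 °C
Reagents that add atoms: none
Why: Fluoride-mediated cleavage of the tertiary triethylsilyl ether.

Step 19
Reactants: 25 tertiary allylic alcohol; 10 4-[(tert-butyldimethylsilyl)oxy]benzoyl chloride
Product: 27 (1R,4R)-C4 4-[(tert-butyldimethylsilyl)oxy]benzoate of 25, via the potassium alkoxide 26 (not isolated)
Conditions: KN(SiMe3)2, THF, −78 °C; then 10, −78 to 0 °C
Reagents that add atoms: none
Why: Acylation of a preformed potassium alkoxide with an aroyl chloride, the standard way to esterify a hindered tertiary alcohol (as in the preparation of tert-butyl benzoates from tert-butoxides).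

Step 20
Reactants: 27 tertiary allylic ester
Product: 29 (1R,4R,5S,6S)-C6 alcohol (trans-fused C9 ketal bearing the C4 aroyl ester), via the C6 alkylborane 28 (not isolated)
Conditions: BH3·THF, THF, 0 °C to rt; then NaBO3·4H2O, THF/H2O, rt
Reagents that add atoms: sodium perborate tetrahydrate, [Na+].[O-]OB=O.O.O.O.O
Why: Hydroboration–oxidation, in which borane adds syn with boron on the less substituted C6 from the face opposite the C1 methyl and C4 aroyloxy groups (as in angular-methyl steroid alkenes), setting C5–H and C6–OH cis to each other and the ring fusion trans; perborate oxidises with retention and is mild towards the ester and the aryl silyl ether.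

Step 21
Reactants: 29 C6 alcohol
Product: 30 C6 tert-butyldimethylsilyl ether of 29
Conditions: t-BuMe2SiOTf, 2,6-lutidine, CH2Cl2, 0 °C
Reagents that add atoms: tert-butyldimethylsilyl trifluoromethanesulfonate, CC(C)(C)[Si](C)(C)OS(=O)(=O)C(F)(F)F
Why: Silyl triflate silylation of the hindered secondary alcohol, which would also re-silylate any phenol set free in step 20.

Step 22
Reactants: 30 ketal
Product: 31 (1R,4R,5S,6S)-C9 ketone bearing the C6 silyl ether and the C4 aroyl ester
Conditions: PPTS, acetone/H2O, 55 °C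
Reagents that add atoms: water, O
Why: Acid-catalysed hydrolysis of the dioxolane under conditions mild enough for the silyl ethers and the tertiary ester.

Step 23
Reactants: 31 ketone
Product: 33 C8-methyl ketone (both C8 epimers), via the lithium enolate 32 (not isolated)
Conditions: LiN(iPr)2, THF, −78 °C; then MeI, −78 to −30 °C
Reagents that add atoms: iodomethane, CI
Why: Kinetic enolate alkylation, in which the lithium amide removes a proton from C8 and not from the neopentyl C10 next to the quaternary C1, and the enolate is methylated at C8, whose configuration is of no consequence.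

Step 24
Reactants: 33 C8-methyl ketone
Product: 35 (1R,4R,5S,6S)-enone C7=C8(CH3)–C9=O bearing the C6 silyl ether and the C4 aroyl ester, via the trimethylsilyl enol ether 34 (not isolated)
Conditions: Me3SiOTf, Et3N, CH2Cl2, 0 °C to rt; then Pd(OAc)2, MeCN, rt
Reagents that add atoms: none
Why: Saegusa–Ito oxidation through the more substituted silyl enol ether; only the C8 enol ether can lead to an enone because C1 carries no hydrogen, and β-hydride elimination into the ring gives the C7=C8 enone.

Step 25
Reactants: 35 bis-silyl enone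
Product: 36 (3R,3aS,4S,8aR)-4-hydroxy-6,8a-dimethyl-7-oxo-3-(propan-2-yl)-1,2,3,3a,4,7,8,8a-octahydroazulen-3-yl 4-hydroxybenzoate (CNP0153637.1; core descriptors 1R,4R,5S,6S)
Conditions: HF·pyridine, pyridine, THF, 0 °C to rt
Reagents that add atoms: none
Why: Fluoride cleavage of the secondary alkyl and the aryl silyl ether with buffered HF·pyridine, a non-basic reagent that avoids base-induced isomerisation of the γ-hydroxy enone and leaves the tertiary ester alone.

**Compound list**

1 | (1-ethoxycyclopropoxy)trimethylsilane | CCOC1(O[Si](C)(C)C)CC1 | starting material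
2 | prop-1-yn-1-ylmagnesium bromide | CC#C[Mg]Br | starting material
3 | 1-ethoxycyclopropan-1-ol | CCOC1(O)CC1 | intermediate
4 | 1-(prop-1-yn-1-yl)cyclopropan-1-ol | CC#CC1(O)CC1 | intermediate
5 | tert-butyldimethyl{[1-(prop-1-yn-1-yl)cyclopropyl]oxy}silane | CC#CC1(O[Si](C)(C)C(C)(C)C)CC1 | intermediate
6 | chloridobis(cyclopentadienyl)[(E)-1-{1-[(tert-butyldimethylsilyl)oxy]cyclopropyl}prop-1-en-2-yl]zirconium | C/C(=C\C1(O[Si](C)(C)C(C)(C)C)CC1)[Zr](Cl)(C2C=CC=C2)C2C=CC=C2 | intermediate
7 | tert-butyl({1-[(E)-2-iodoprop-1-en-1-yl]cyclopropyl}oxy)dimethylsilane | C/C(I)=C\C1(O[Si](C)(C)C(C)(C)C)CC1 | intermediate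
8 | 4-hydroxybenzoic acid | OC(=O)c1ccc(O)cc1 | starting material
9 | tert-butyldimethylsilyl 4-[(tert-butyldimethylsilyl)oxy]benzoate | CC(C)(C)[Si](C)(C)OC(=O)c1ccc(O[Si](C)(C)C(C)(C)C)cc1 | intermediate
10 | 4-[(tert-butyldimethylsilyl)oxy]benzoyl chloride | ClC(=O)c1ccc(O[Si](C)(C)C(C)(C)C)cc1 | intermediate
11 | 3-methylbutanal | CC(C)CC=O | starting material
12 | 3-methyl-2-methylidenebutanal | CC(C)C(=C)C=O | intermediate
13 | 3-methyl-2-methylidenebutan-1-ol | CC(C)C(=C)CO | intermediate
14 | [(2R)-2-(propan-2-yl)oxiran-2-yl]methanol | OC[C@@]1(CO1)C(C)C | intermediate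
15 | (2S)-2-{[(4-methoxyphenyl)methoxy]methyl}-2-(propan-2-yl)oxirane | COc1ccc(COC[C@@]2(CO2)C(C)C)cc1 | intermediate
16 | (3S)-3-{[(4-methoxyphenyl)methoxy]methyl}-4-methylpent-1-en-3-ol | COc1ccc(COC[C@@](O)(C=C)C(C)C)cc1 | intermediate
17 | triethyl{[(3S)-3-{[(4-methoxyphenyl)methoxy]methyl}-4-methylpent-1-en-3-yl]oxy}silane | COc1ccc(COC[C@@](O[Si](CC)(CC)CC)(C=C)C(C)C)cc1 | intermediate
18 | 9-[(3R)-3-{[(4-methoxyphenyl)methoxy]methyl}-4-methyl-3-[(triethylsilyl)oxy]pentyl]-9-borabicyclo[3.3.1]nonane | COc1ccc(COC[C@@](O[Si](CC)(CC)CC)(CCB2C3CCCC2CCC3)C(C)C)cc1 | intermediate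
19 | 1-methoxy-4-({[(2R,5E)-6-{1-[(tert-butyldimethylsilyl)oxy]cyclopropyl}-5-methyl-2-(propan-2-yl)-2-[(triethylsilyl)oxy]hex-5-en-1-yl]oxy}methyl)benzene | COc1ccc(COC[C@@](O[Si](CC)(CC)CC)(CC/C(C)=C/C2(O[Si](C)(C)C(C)(C)C)CC2)C(C)C)cc1 | intermediate
20 | (2R,5E)-6-{1-[(tert-butyldimethylsilyl)oxy]cyclopropyl}-5-methyl-2-(propan-2-yl)-2-[(triethylsilyl)oxy]hex-5-en-1-ol | OC[C@@](O[Si](CC)(CC)CC)(CC/C(C)=C/C1(O[Si](C)(C)C(C)(C)C)CC1)C(C)C | intermediate
21 | (2R,5E)-6-{1-[(tert-butyldimethylsilyl)oxy]cyclopropyl}-5-methyl-2-(propan-2-yl)-2-[(triethylsilyl)oxy]hex-5-enal | O=C[C@@](O[Si](CC)(CC)CC)(CC/C(C)=C/C1(O[Si](C)(C)C(C)(C)C)CC1)C(C)C | intermediate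
22 | tert-butyl({1-[(1E,5R)-2-methyl-5-(propan-2-yl)-5-[(triethylsilyl)oxy]hept-1-en-6-yn-1-yl]cyclopropyl}oxy)dimethylsilane (cycloaddition precursor) | C#C[C@@](O[Si](CC)(CC)CC)(CC/C(C)=C/C1(O[Si](C)(C)C(C)(C)C)CC1)C(C)C | intermediate
23 | (3R,8aR)-7-[(tert-butyldimethylsilyl)oxy]-8a-methyl-3-(propan-2-yl)-3-[(triethylsilyl)oxy]-1,2,3,5,6,8a-hexahydroazulene (cycloadduct; core 1R,4R; C5=C6 and C9=C10) | C1CC=C2[C@](C)(CC[C@@]2(O[Si](CC)(CC)CC)C(C)C)C=C1O[Si](C)(C)C(C)(C)C | intermediate
24 | (1R,4R)-C9 ethylene ketal of the C5=C6 alkene, C4 triethylsilyl ether | C1CC=C2[C@](C)(CC[C@@]2(O[Si](CC)(CC)CC)C(C)C)CC13OCCO3 | intermediate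
25 | (1R,4R)-C9 ethylene ketal of the C5=C6 alkene, free C4 tertiary alcohol | C1CC=C2[C@](C)(CC[C@@]2(O)C(C)C)CC13OCCO3 | intermediate
26 | potassium C4 alkoxide of 25 | C1CC=C2[C@](C)(CC[C@@]2([O-])C(C)C)CC13OCCO3.[K+] | intermediate
27 | (1R,4R)-C4 4-[(tert-butyldimethylsilyl)oxy]benzoate of 25 | C1CC=C2[C@](C)(CC[C@@]2(OC(=O)c4ccc(O[Si](C)(C)C(C)(C)C)cc4)C(C)C)CC13OCCO3 | intermediate
28 | (1R,4R,5R,6S)-C6 borane of 27 (C5–H and C6–B on the face opposite the C1 methyl) | C1C[C@H](B)[C@@H]2[C@](C)(CC[C@@]2(OC(=O)c4ccc(O[Si](C)(C)C(C)(C)C)cc4)C(C)C)CC13OCCO3 | intermediate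
29 | (1R,4R,5S,6S)-C6 alcohol, trans-fused, C9 ethylene ketal, C4 4-[(tert-butyldimethylsilyl)oxy]benzoate | C1C[C@H](O)[C@@H]2[C@](C)(CC[C@@]2(OC(=O)c4ccc(O[Si](C)(C)C(C)(C)C)cc4)C(C)C)CC13OCCO3 | intermediate
30 | C6 tert-butyldimethylsilyl ether of 29 | C1C[C@H](O[Si](C)(C)C(C)(C)C)[C@@H]2[C@](C)(CC[C@@]2(OC(=O)c4ccc(O[Si](C)(C)C(C)(C)C)cc4)C(C)C)CC13OCCO3 | intermediate
31 | (1R,4R,5S,6S)-C9 ketone, C6 silyl ether, C4 aroyl ester | O=C1CC[C@H](O[Si](C)(C)C(C)(C)C)[C@@H]2[C@](C)(CC[C@@]2(OC(=O)c3ccc(O[Si](C)(C)C(C)(C)C)cc3)C(C)C)C1 | intermediate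
32 | lithium C8=C9 enolate of 31 | [Li+].[O-]C1=CC[C@H](O[Si](C)(C)C(C)(C)C)[C@@H]2[C@](C)(CC[C@@]2(OC(=O)c3ccc(O[Si](C)(C)C(C)(C)C)cc3)C(C)C)C1 | intermediate
33 | C8-methyl ketone (both C8 epimers) | O=C1C(C)C[C@H](O[Si](C)(C)C(C)(C)C)[C@@H]2[C@](C)(CC[C@@]2(OC(=O)c3ccc(O[Si](C)(C)C(C)(C)C)cc3)C(C)C)C1 | intermediate
34 | C8=C9 trimethylsilyl enol ether of 33 | C[Si](C)(C)OC1=C(C)C[C@H](O[Si](C)(C)C(C)(C)C)[C@@H]2[C@](C)(CC[C@@]2(OC(=O)c3ccc(O[Si](C)(C)C(C)(C)C)cc3)C(C)C)C1 | intermediate
35 | (1R,4R,5S,6S)-enone C7=C8(CH3)–C9=O, C6 silyl ether, C4 4-[(tert-butyldimethylsilyl)oxy]benzoate | O=C1C(C)=C[C@H](O[Si](C)(C)C(C)(C)C)[C@@H]2[C@](C)(CC[C@@]2(OC(=O)c3ccc(O[Si](C)(C)C(C)(C)C)cc3)C(C)C)C1 | intermediate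
36 | (3R,3aS,4S,8aR)-4-hydroxy-6,8a-dimethyl-7-oxo-3-(propan-2-yl)-1,2,3,3a,4,7,8,8a-octahydroazulen-3-yl 4-hydroxybenzoate | CC1=C[C@H](O)[C@@H]2[C@](C)(CC[C@@]2(OC(=O)c2ccc(O)cc2)C(C)C)CC1=O | target

**Step count**

Total: 25 steps. Longest linear sequence: 20 steps (steps 6–25, from 3-methylbutanal); steps 1–3 and 4–5 are side branches.

**Steps most likely to fail**

1. Step 16. The two C4 substituents may discriminate only weakly between the faces of the forming cyclopentene, so both C1 epimers could form, and turnover at the fully substituted alkene terminus may be slow. Fallback: stereocontrol is moved from the substrate to the catalyst. The same precursor 22 is cyclised to 23 with a cationic monovalent rhodium catalyst carrying an enantiopure diphosphine, [Rh((R)-BINAP)]SbF6 or its (S)-antipode, in 1,2-dichloroethane, the known enantioselective form of this cycloaddition. The antipode matched with C4 is used, so that the ligand rather than C4 fixes the face at C1. The fallback sets out from 22, returns at 23 and passes through no new compound (F0).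

2. Step 20. Borane may add with low facial selectivity, or add so slowly to the hindered alkene that the ester is reduced. Fallback: C5 is set by equilibration and C6 by a hydroxyl-directed reduction, setting out from 25.
   - Hydroboration–oxidation of 25 (BH3·THF; NaBO3·4H2O) goes through the borane F1 to the diol F2, taken as whatever C5/C6 mixture results.
   - Dess–Martin oxidation gives the C6 ketone, and DBU in toluene should equilibrate C5 to the trans-fused hydroxy ketone F3, in which C6 lies next to the C4 hydroxyl rather than the isopropyl group.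
   - Me4NBH(OAc)3 in MeCN/AcOH at −20 °C delivers hydride from the C4 oxygen to the face of C6 that carries it (Evans–Saksena reduction). This should give the anti-diol F4, with the C6 hydroxyl on the face opposite the C4 oxygen as the target requires.
   - Selective silylation of the secondary alcohol (t-BuMe2SiOTf, 2,6-lutidine, −78 °C) gives the C6 silyl ether F5, and acylation of its potassium alkoxide F6 with 10 under the conditions of step 19 returns to the route at 30.

3. Step 19. The very hindered tertiary alkoxide may be acylated incompletely while the acid chloride is consumed in other ways. Fallback: the ester is assembled from the carbonate side, so that the electrophile meeting the hindered oxygen is small. Setting out from 25, the alkoxide 26 is treated with 1,1'-carbonyldiimidazole to give the imidazole-1-carboxylate F7. 4-[(tert-Butyldimethylsilyl)oxy]phenylmagnesium bromide F8, made from (4-bromophenoxy)(tert-butyl)dimethylsilane and magnesium, then displaces imidazole at −78 to 0 °C and gives 27, where the route is rejoined. The hindered ester should not take up a second equivalent.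

Further compounds
F0 | step 16 | none | none
F1 | step 20 | C6 borane of 25 with O-borylated C4 oxygen (C5/C6 mixture) | C1CC(B)C2[C@](C)(CC[C@@]2(OB)C(C)C)CC13OCCO3
F2 | step 20 | C4,C6-diol of the C9 ethylene ketal (C5/C6 mixture) | C1CC(O)C2[C@](C)(CC[C@@]2(O)C(C)C)CC13OCCO3
F3 | step 20 | trans-fused C6 ketone with free C4 alcohol, C9 ethylene ketal | C1CC(=O)[C@@H]2[C@](C)(CC[C@@]2(O)C(C)C)CC13OCCO3
F4 | step 20 | (1R,4R,5S,6S)-C4,C6-anti-diol, C9 ethylene ketal | C1C[C@H](O)[C@@H]2[C@](C)(CC[C@@]2(O)C(C)C)CC13OCCO3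
F5 | step 20 | C6 tert-butyldimethylsilyl ether of F4 | C1C[C@H](O[Si](C)(C)C(C)(C)C)[C@@H]2[C@](C)(CC[C@@]2(O)C(C)C)CC13OCCO3
F6 | step 20 | potassium C4 alkoxide of F5 | C1C[C@H](O[Si](C)(C)C(C)(C)C)[C@@H]2[C@](C)(CC[C@@]2([O-])C(C)C)CC13OCCO3.[K+]
F7 | step 19 | C4 imidazole-1-carboxylate of 25 | C1CC=C2[C@](C)(CC[C@@]2(OC(=O)n4ccnc4)C(C)C)CC13OCCO3
F8 | step 19 | 4-[(tert-butyldimethylsilyl)oxy]phenylmagnesium bromide | CC(C)(C)[Si](C)(C)Oc1ccc([Mg]Br)cc1
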